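**Retrosynthetic overview**

1. Feature: ring A (C4a, C5, C6, C7, C8, C8a) carries oxygen on C5, C7 and C8a and the C4 carbonyl carbon on C4a. This is the pattern of an acylphloroglucinol, that is, of a folded poly-β-carbonyl chain, and the methoxyls on C6 and C8 sit on the two carbons between those oxygens.
2. Ring C (last): the O1–C2 bond is cut, which leads back to the 2-hydroxyaryl 1,3-diketone 9. Compound 9 is symmetric about ring A, so either flanking hydroxyl gives 10.
3. Ring A (key): the C4a–C8a bond is cut, which leads back to the open-chain tetraketo ester 8. Its C6 attacks its ester carbon C1, and all ring A oxygens and the C4 carbonyl are already in the chain.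
4. Chain 8 is grown outward from the ring B ketone: acetylation of 1, two terminal methoxyacetylations of the derived polyanions, then terminal carboxylation and O-methylation. A methoxymalonate diester is not used as the last unit, because its acidic methine would protonate the polyanion instead of acylating it.
5. Ring order: ring B is bought, ring A is closed in step 5, ring C in step 6.

Key step: step 5

Remark: compounds 3 and 5 to 9 are keto–enol mixtures drawn in the keto form. The methoxy-bearing sp3 carbons of 6, 7 and 8 are configurationally labile and left undefined (mixtures of epimers), since they become aromatic carbons in step 5. The target has no stereocentre.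

**Route**

Step 1
Reactants: 1 2',3'-dimethoxyacetophenone; 2 ethyl acetate
Product: 3 1-(2,3-dimethoxyphenyl)butane-1,3-dione
Conditions: NaH (2.2 equiv), EtOAc (excess), THF, reflux; then aq HCl
Reagents that add atoms: none
Why: Crossed Claisen condensation in which the sodium enolate of the methyl ketone is acylated by ethyl acetate and the equilibrium is drawn to the product by deprotonation of the more acidic β-diketone.

Step 2
Reactants: 3 1-(2,3-dimethoxyphenyl)butane-1,3-dione; 4 methyl methoxyacetate
Product: 5 1-(2,3-dimethoxyphenyl)-6-methoxyhexane-1,3,5-trione
Conditions: LiN(iPr)2 (2.1 equiv per 3), THF, 0 °C; then 4 (0.5 equiv), 0 °C to rt; cold aq HCl (excess 3 recovered)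
Reagents that add atoms: none
Why: Terminal Claisen acylation of a β-diketone dianion, in which the methyl carbanion formed by the second deprotonation is the most basic site and attacks the chelating α-methoxy ester, while half of the dianion serves as base for the more acidic triketone.

Step 3
Reactants: 5 1-(2,3-dimethoxyphenyl)-6-methoxyhexane-1,3,5-trione; 4 methyl methoxyacetate
Product: 6 1-(2,3-dimethoxyphenyl)-6,8-dimethoxyoctane-1,3,5,7-tetraone
Conditions: LiN(iPr)2 (3.1 equiv per 5), THF, 0 °C; then 4 (0.5 equiv), 0 °C; cold aq HCl; crude product used at once
Reagents that add atoms: none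
Why: The same terminal Claisen acylation one level higher, in which the third deprotonation of 5 can only occur at the methoxymethyl end and this carbanion should add to the activated ester faster than it abstracts its α-proton, the tetraketone staying protected as its polyenolate until the cold acidic quench.

Step 4
Reactants: 6 1-(2,3-dimethoxyphenyl)-6,8-dimethoxyoctane-1,3,5,7-tetraone
Product: 8 methyl 9-(2,3-dimethoxyphenyl)-2,4-dimethoxy-3,5,7,9-tetraoxononanoate, via tetraketo acid 7 (not isolated)
Conditions: LiN(iPr)2 (4.2 equiv), THF, -78 to 0 °C; CO2 (excess), -78 °C; cold aq HCl, Et2O extraction; then CH2N2 (1 equiv), Et2O, 0 °C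
Reagents that add atoms: carbon dioxide O=C=O; diazomethane C=[N+]=[N-]
Why: Terminal carboxylation of a polyanion, in which the fourth and most basic carbanion at the methoxymethyl end takes up CO2, the carboxylate formed cannot protonate unreacted tetraanion, and diazomethane esterifies the free acid 7 much faster than it O-methylates the hydrogen-bonded enols.

Step 5
Reactants: 8 methyl 9-(2,3-dimethoxyphenyl)-2,4-dimethoxy-3,5,7,9-tetraoxononanoate
Product: 9 1-(2,3-dimethoxyphenyl)-3-(2,4,6-trihydroxy-3,5-dimethoxyphenyl)propane-1,3-dione
Conditions: Mg(OMe)2 (5 equiv), MeOH, 25 °C then reflux; cold 1 M HCl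
Reagents that add atoms: none
Why: Mg(OMe)2 should hold 8 (chain numbered from the ester carbon C1 to the aryl ketone carbon C9) as a chelated polyenolate in which the C6 carbanion, flanked by the C5 and C7 carbonyls, adds to the ester carbonyl C1 and expels methoxide, and the cyclic triketone so formed tautomerises at once to the arene because C2 and C4 each keep one hydrogen beside their methoxyl; the new C6–C1 bond is the C4a–C8a bond of the flavone. The closest known reaction is the Claisen-mode cyclisation of 3,5,7-triketo esters to acylphloroglucinols under Mg(OMe)2 or hydroxide, the laboratory counterpart of chalcone-type polyketide folding. Ring A closes in a 6-exo-trig mode, the attacked C=O lying outside the new ring. No stereocentre is formed, and the two labile methoxy-bearing carbons C2 and C4 end as the sp2 carbons C8 and C6 of the flavone. The selectivity needed is C-acylation at C1 in preference to aldol closure of C8 onto the C3 ketone (the only aldol mode that can aromatise), to lactonisation to a pyranone and to chain scission by methoxide. Three features of 8 should secure it: the α-methoxy ester is a bidentate site for magnesium and so the most electrophilic carbonyl, the C3 ketone lies between two acidic methines and stays enolised (aldol additions from C2 or C4 would give quaternary carbons that cannot aromatise and revert, and a pyranone reopens in methoxide), and only the Claisen path ends in an aromatic phenoxide that does not revert.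

Step 6
Reactants: 9 1-(2,3-dimethoxyphenyl)-3-(2,4,6-trihydroxy-3,5-dimethoxyphenyl)propane-1,3-dione
Product: 10 5,7-dihydroxy-6,8-dimethoxy-2-(2,3-dimethoxyphenyl)-4H-chromen-4-one (5,7-dihydroxy-6,8,2',3'-tetramethoxyflavone)
Conditions: H2SO4 (cat.), AcOH, 90 °C
Reagents that add atoms: none
Why: Acid-catalysed cyclodehydration of a 2-hydroxyaryl 1,3-diketone (the closing stage of a Baker–Venkataraman flavone synthesis), in which a hydroxyl ortho to the acyl group adds to the enolised carbonyl next to ring B and water is lost, the two ortho hydroxyls being equivalent so that a single flavone should result.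

**Compound list**

1 | 2',3'-dimethoxyacetophenone | CC(=O)c1cccc(OC)c1OC | starting material
2 | ethyl acetate | CCOC(C)=O | starting material
3 | 1-(2,3-dimethoxyphenyl)butane-1,3-dione | CC(=O)CC(=O)c1cccc(OC)c1OC | intermediate
4 | methyl methoxyacetate | COCC(=O)OC | starting material
5 | 1-(2,3-dimethoxyphenyl)-6-methoxyhexane-1,3,5-trione | COCC(=O)CC(=O)CC(=O)c1cccc(OC)c1OC | intermediate
6 | 1-(2,3-dimethoxyphenyl)-6,8-dimethoxyoctane-1,3,5,7-tetraone (racemic, enolisable) | COCC(=O)C(OC)C(=O)CC(=O)CC(=O)c1cccc(OC)c1OC | intermediate
7 | 9-(2,3-dimethoxyphenyl)-2,4-dimethoxy-3,5,7,9-tetraoxononanoic acid (mixture of epimers and enol tautomers) | OC(=O)C(OC)C(=O)C(OC)C(=O)CC(=O)CC(=O)c1cccc(OC)c1OC | intermediate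
8 | methyl 9-(2,3-dimethoxyphenyl)-2,4-dimethoxy-3,5,7,9-tetraoxononanoate (mixture of epimers and enol tautomers) | COC(=O)C(OC)C(=O)C(OC)C(=O)CC(=O)CC(=O)c1cccc(OC)c1OC | intermediate
9 | 1-(2,3-dimethoxyphenyl)-3-(2,4,6-trihydroxy-3,5-dimethoxyphenyl)propane-1,3-dione | COc1cccc(C(=O)CC(=O)c2c(O)c(OC)c(O)c(OC)c2O)c1OC | intermediate
10 | 5,7-dihydroxy-6,8-dimethoxy-2-(2,3-dimethoxyphenyl)-4H-chromen-4-one | COc1cccc(-c2cc(=O)c3c(O)c(OC)c(O)c(OC)c3o2)c1OC | target

**Step count**

Total steps: 6. Longest linear sequence: 6 steps (1 to 3 to 5 to 6 to 8 to 9 to 10).

**Steps most likely to fail**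

Step 5. The acyl substitution at C1 may be outrun by aldol closure of C8 onto the C3 ketone, by lactonisation, or by methoxide-induced scission of the chain. The fallback gives up the folding of a chain and takes ring A from a preformed arene, adding the C6 and C8 oxygens late. It sets out from 1 and comes back to the route at 10. Compound 1 is C-ethoxycarbonylated (NaH, diethyl carbonate, toluene, reflux) to ethyl 3-(2,3-dimethoxyphenyl)-3-oxopropanoate F1. F1 is heated neat with phloroglucinol (benzene-1,3,5-triol) at about 240 °C (Mentzer-type thermal chromone synthesis) to give 5,7-dihydroxy-2-(2,3-dimethoxyphenyl)-4H-chromen-4-one F2. NBS (2 equiv, DMF, 0 °C) should brominate the two free positions of ring A to give 6,8-dibromo-5,7-dihydroxy-2-(2,3-dimethoxyphenyl)-4H-chromen-4-one F3. NaOMe with CuBr in DMF–MeOH at 120 °C (Ullmann-type methoxylation) should then exchange both bromides for methoxyl and deliver 10.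

Step 3. Proton transfer from the enolisable ester to the trianion may return 5 and leave the ester to self-condense, and the released tetraketone may undergo aldol cyclisation during work-up. The fallback replaces the second linear extension by a convergent union. It sets out from 3 and 4 and comes back at 6. Compound 4 is self-condensed (NaH, THF, reflux; Claisen condensation) to methyl 2,4-dimethoxy-3-oxobutanoate F4. F4 is converted to its lithium enolate (LiN(iPr)2, 1 equiv, THF, 0 °C) and added to the dianion of 3 (LiN(iPr)2, 2 equiv per 3; two equiv of dianion per F4). The terminal carbanion of 3 should displace methoxide from the ester carbon of the enolate, whose only remaining protons are the weakly acidic C4 hydrogens, and cold acidic work-up should give 6 (acylation of a diketone dianion by a β-keto ester salt).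

Step 4. The carboxylation may be incomplete or occur at an internal carbon, the β-keto acid 7 may lose CO2 during isolation, the tetraketone may cyclise while the tetraanion is formed, and diazomethane may O-methylate enols. The fallback carries the ester terminus from the first step and adds the aryl ketone last, so that no tetraketone is carboxylated. It sets out from 4 and comes back at 8. Methyl 2,4-dimethoxy-3-oxobutanoate F4 (made from 4 as above) is converted to its dianion (NaH, then n-BuLi, THF, 0 °C) and acetylated at C4 with ethyl acetate 2 to give methyl 2,4-dimethoxy-3,5-dioxohexanoate F5. The trianion of F5 (LiN(iPr)2, 3 equiv) is acetylated at its terminal methyl with 2 to give methyl 2,4-dimethoxy-3,5,7-trioxooctanoate F6. The tetraanion of F6 (LiN(iPr)2, 4 equiv, THF, 0 °C) is aroylated at its terminal methyl with methyl 2,3-dimethoxybenzoate, a non-enolisable ester, to give 8. In each polyanion the ester group is masked as its enolate, so no premature ring closure is expected.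

**Further compounds**

F1 | step 5 | ethyl 3-(2,3-dimethoxyphenyl)-3-oxopropanoate | CCOC(=O)CC(=O)c1cccc(OC)c1OC
F2 | step 5 | 5,7-dihydroxy-2-(2,3-dimethoxyphenyl)-4H-chromen-4-one | COc1cccc(-c2cc(=O)c3c(O)cc(O)cc3o2)c1OC
F3 | step 5 | 6,8-dibromo-5,7-dihydroxy-2-(2,3-dimethoxyphenyl)-4H-chromen-4-one | COc1cccc(-c2cc(=O)c3c(O)c(Br)c(O)c(Br)c3o2)c1OC
F4 | step 3 | methyl 2,4-dimethoxy-3-oxobutanoate (racemic, enolisable) | COCC(=O)C(OC)C(=O)OC
F5 | step 4 | methyl 2,4-dimethoxy-3,5-dioxohexanoate (mixture of epimers and enol tautomers) | CC(=O)C(OC)C(=O)C(OC)C(=O)OC
F6 | step 4 | methyl 2,4-dimethoxy-3,5,7-trioxooctanoate (mixture of epimers and enol tautomers) | CC(=O)CC(=O)C(OC)C(=O)C(OC)C(=O)OC
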